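A direct plan would build the ring as an arene: a (CO)5Cr alkenyl(methoxy)carbene would be heated with the silylated (S)-propargylic ether A1 to give the p-methoxyphenol A2, which would be oxidised to a quinone monoketal, desilylated to diol A3, epoxidised, acetylated and hydrolysed. Its weakest steps would be:
- the benzannulation, because it needs stoichiometric chromium and a hindered alkyne that carries an acetal and a doubly allylic silyl ether, and must win orientation and phenol-versus-cyclobutenone selectivity together;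
- the epoxidation of A3, because its facial selectivity would hang only on a lithium chelate of the free side-chain carbinol;
- the closing acid hydrolysis of two ketals, because it runs beside the oxirane and an ionisable allylic acetate.
Four silylation and desilylation steps would add length without complexity.

The new route would close the oxirane first and the carbocycle last. Sharpless epoxidation of an achiral allylic alcohol, whose two identical arms on the quaternary C5 are the future C4 and C7, sets C6; lactonisation onto C1 then tells the arms apart and fixes C5. The oxirane relays its configuration to C7 by chelation-controlled addition of the C8–C12 dienyl unit to the C7 aldehyde. Only then is the six-membered ring made, by ring-closing metathesis at C2=C3 between vinyl groups on the carbonyl carbons C1 and C4, which the C5–C6 oxirane holds cis. No chromium carbene and no face-selective ring epoxidation are needed, and the last step is a neutral oxidation, not an acid hydrolysis.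

Key step: step 12

Remark: atoms carry the numbers of the target (ring C1(=O)–C2(CH2OAc)=C3H–C4(=O)–C5–C6 with the oxirane on C5–C6, side chain C7(OAc)–C8H=C9(CH3)–C10H=C11H–C12HO); the C4 carbinol made in step 11 is assumed to form as a mixture of epimers (5RS in the bicyclic names, unspecified in the SMILES), which is without consequence because step 18 oxidises this carbon.

Step 1
Reactants: 1 2,2-dimethyl-1,3-dioxan-5-one; 2 ethyl 2-(triphenyl-λ5-phosphanylidene)acetate
Product: 3 ethyl 2-(2,2-dimethyl-1,3-dioxan-5-ylidene)acetate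
Conditions: toluene, 80 °C
Reagents that add atoms: none
Why: Wittig olefination with a stabilised ylide; because ketone 1 is symmetric the trisubstituted alkene has no E/Z isomers and the two ring CH2O arms (future C4 and C7) stay equivalent.

Step 2
Reactants: 3 ethyl 2-(2,2-dimethyl-1,3-dioxan-5-ylidene)acetate
Product: 4 2-(2,2-dimethyl-1,3-dioxan-5-ylidene)ethan-1-ol
Conditions: i-Bu2AlH (2.2 equiv), CH2Cl2, −78 °C; aq. potassium sodium tartrate
Reagents that add atoms: none
Why: 1,2-Reduction of the conjugated ester by i-Bu2AlH at low temperature should give the allylic alcohol and leave the acetonide untouched.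

Step 3
Reactants: 4 2-(2,2-dimethyl-1,3-dioxan-5-ylidene)ethan-1-ol
Product: 5 [(2R)-6,6-dimethyl-1,5,7-trioxaspiro[2.5]octan-2-yl]methanol
Conditions: Ti(OiPr)4 (10 mol %), D-(−)-diisopropyl tartrate (12 mol %), t-BuOOH (2 equiv), 4 Å molecular sieves, CH2Cl2, −20 °C
Reagents that add atoms: tert-butyl hydroperoxide, CC(C)(C)OO
Why: Sharpless asymmetric epoxidation of a 3,3-disubstituted primary allylic alcohol, a well-behaved substrate class, in which the D-(−)-tartrate–titanium complex delivers oxygen to one enantioface and so sets the oxirane CH (C6, here 2R), while the spiro carbon C5 is not yet a stereocentre because its two arms are identical.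

Step 4
Reactants: 5 [(2R)-6,6-dimethyl-1,5,7-trioxaspiro[2.5]octan-2-yl]methanol
Product: 7 (1S,5S)-5-(hydroxymethyl)-3,6-dioxabicyclo[3.1.0]hexan-2-one, via epoxy acid 6 (not isolated)
Conditions: TEMPO (0.2 equiv), PhI(OAc)2 (2.1 equiv), MeCN/H2O (1:1), rt; then p-TsOH·H2O (0.2 equiv), 40 °C
Reagents that add atoms: water, O
Why: Nitroxyl-catalysed oxidation takes the primary alcohol to the acid, and acid then cleaves the acetonide so that only the hydroxymethyl arm cis to the carboxyl can close the γ-lactone (the only fusion an oxirane allows), a desymmetrising lactonisation that makes C5 a defined quaternary stereocentre relayed from C6 and leaves the trans arm (C7) as a free alcohol.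

Step 5
Reactants: 7 (1S,5S)-5-(hydroxymethyl)-3,6-dioxabicyclo[3.1.0]hexan-2-one
Product: 8 (1S,5S)-4-oxo-3,6-dioxabicyclo[3.1.0]hexane-1-carbaldehyde
Conditions: Dess–Martin periodinane, NaHCO3, CH2Cl2, 0 °C → rt
Reagents that add atoms: none
Why: Dess–Martin oxidation of the neopentyl-type primary alcohol should give an aldehyde that cannot enolise, so C5 is safe.

Step 6
Reactants: 9 (2E)-pent-2-en-4-yn-1-ol
Product: 10 tert-butyl[(2E)-pent-2-en-4-yn-1-yloxy]diphenylsilane
Conditions: t-BuPh2SiCl, imidazole, CH2Cl2, 0 °C → rt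
Reagents that add atoms: tert-butyl(chloro)diphenylsilane, CC(C)(C)[Si](Cl)(c1ccccc1)c1ccccc1
Why: Imidazole-promoted silylation of the primary allylic alcohol; the tert-butyldiphenylsilyl ether is chosen because it must outlast the later selective removal of a triethylsilyl group.

Step 7
Reactants: 10 tert-butyl[(2E)-pent-2-en-4-yn-1-yloxy]diphenylsilane
Product: 12 tert-butyl{[(2E,4E)-5-iodo-4-methylpenta-2,4-dien-1-yl]oxy}diphenylsilane, via alkenylalane 11 (not isolated)
Conditions: Me3Al (2.5 equiv), Cp2ZrCl2 (0.25 equiv), CH2Cl2, 0 °C → rt; then I2, THF, −30 °C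
Reagents that add atoms: trimethylaluminium, C[Al](C)C; iodine, II
Why: Zirconium-catalysed carboalumination (Negishi) adds methyl and aluminium syn across the terminal alkyne with methyl on the internal carbon, and iodinolysis with retention gives the (E)-alkenyl iodide, which fixes the C8=C9 geometry.

Step 8
Reactants: 8 (1S,5S)-4-oxo-3,6-dioxabicyclo[3.1.0]hexane-1-carbaldehyde; 12 tert-butyl{[(2E,4E)-5-iodo-4-methylpenta-2,4-dien-1-yl]oxy}diphenylsilane
Product: 16 (1S,5S)-5-[(1S,2E,4E)-6-{[tert-butyl(diphenyl)silyl]oxy}-3-methyl-1-[(triethylsilyl)oxy]hexa-2,4-dien-1-yl]-3,6-dioxabicyclo[3.1.0]hexan-2-one, via alkenyllithium 13 (not isolated), via alkenylmagnesium bromide 14 (not isolated), via carbinol 15 (not isolated)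
Conditions: 12, t-BuLi (2.1 equiv), Et2O, −78 °C; MgBr2·OEt2 (1.2 equiv); add to 8 premixed with MgBr2·OEt2 (1.5 equiv) in CH2Cl2, −78 °C; then Et3SiOTf, 2,6-lutidine, −78 → 0 °C
Reagents that add atoms: triethylsilyl trifluoromethanesulfonate, CC[Si](CC)(CC)OS(=O)(=O)C(F)(F)F
Why: Chelation-controlled (Cram-chelate) addition of an alkenylmagnesium reagent made by iodine–lithium exchange and transmetalation, in which magnesium should bridge the formyl and oxirane oxygens so that the alkenyl group attacks anti to the C5–C6 bond and sets (7S), the lactone being too slow to compete at −78 °C and the alkoxide being silylated in the same flask.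

Step 9
Reactants: 16 (1S,5S)-5-[(1S,2E,4E)-6-{[tert-butyl(diphenyl)silyl]oxy}-3-methyl-1-[(triethylsilyl)oxy]hexa-2,4-dien-1-yl]-3,6-dioxabicyclo[3.1.0]hexan-2-one
Product: 17 (2S,3S)-3-[(1S,2E,4E)-6-{[tert-butyl(diphenyl)silyl]oxy}-3-methyl-1-[(triethylsilyl)oxy]hexa-2,4-dien-1-yl]-3-(hydroxymethyl)-N-methoxy-N-methyloxirane-2-carboxamide
Conditions: MeNH(OMe)·HCl (3 equiv), i-PrMgCl (6 equiv), THF, −20 °C
Reagents that add atoms: N,O-dimethylhydroxylamine hydrochloride, CNOC.Cl
Why: Aminolysis of the strained lactone by the magnesium amide gives the N-methoxy-N-methylamide (Weinreb amide) and frees the C4 hydroxyl; the product would be oxidised at once to forestall relactonisation.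

Step 10
Reactants: 17 (2S,3S)-3-[(1S,2E,4E)-6-{[tert-butyl(diphenyl)silyl]oxy}-3-methyl-1-[(triethylsilyl)oxy]hexa-2,4-dien-1-yl]-3-(hydroxymethyl)-N-methoxy-N-methyloxirane-2-carboxamide
Product: 18 (2S,3S)-3-[(1S,2E,4E)-6-{[tert-butyl(diphenyl)silyl]oxy}-3-methyl-1-[(triethylsilyl)oxy]hexa-2,4-dien-1-yl]-3-formyl-N-methoxy-N-methyloxirane-2-carboxamide
Conditions: Dess–Martin periodinane, NaHCO3, CH2Cl2, 0 °C
Reagents that add atoms: none
Why: Buffered Dess–Martin oxidation of the primary alcohol; the aldehyde sits on the quaternary C5 and cannot epimerise.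

Step 11
Reactants: 18 (2S,3S)-3-[(1S,2E,4E)-6-{[tert-butyl(diphenyl)silyl]oxy}-3-methyl-1-[(triethylsilyl)oxy]hexa-2,4-dien-1-yl]-3-formyl-N-methoxy-N-methyloxirane-2-carboxamide
Product: 19 1-[(2S,3S)-3-[(1S,2E,4E)-6-{[tert-butyl(diphenyl)silyl]oxy}-3-methyl-1-[(triethylsilyl)oxy]hexa-2,4-dien-1-yl]-3-[(1RS)-1-hydroxyprop-2-en-1-yl]oxiran-2-yl]prop-2-en-1-one
Conditions: CH2=CHMgBr (3 equiv), THF, −78 → −10 °C; aq. NH4Cl
Reagents that add atoms: vinylmagnesium bromide, C=C[Mg]Br
Why: Grignard addition and Weinreb ketone synthesis in one operation: the aldehyde gives the C4 allylic alkoxide (either epimer serves), while the amide, or the lactone that the alkoxide may form from it, gives a tetrahedral magnesium adduct that releases the vinyl ketone only on work-up, so that over-addition is avoided.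

Step 12
Reactants: 19 1-[(2S,3S)-3-[(1S,2E,4E)-6-{[tert-butyl(diphenyl)silyl]oxy}-3-methyl-1-[(triethylsilyl)oxy]hexa-2,4-dien-1-yl]-3-[(1RS)-1-hydroxyprop-2-en-1-yl]oxiran-2-yl]prop-2-en-1-one
Product: 20 (1S,5RS,6S)-6-[(1S,2E,4E)-6-{[tert-butyl(diphenyl)silyl]oxy}-3-methyl-1-[(triethylsilyl)oxy]hexa-2,4-dien-1-yl]-5-hydroxy-7-oxabicyclo[4.1.0]hept-3-en-2-one
Conditions: second-generation Grubbs catalyst (5 mol %), CH2Cl2 (2 mM), 40 °C
Reagents that add atoms: none
Why: The ruthenium alkylidene should load on the electron-richer vinyl group of the C4 allylic alcohol, add across the terminal alkene of the vinyl ketone on C1 and expel ethene through a ruthenacyclobutane, so that C2=C3 forms; the closest known reaction type is the ring-closing olefin metathesis of hydroxy dienones to 4-hydroxycyclohex-2-enones. The ring closed is the six-membered carbocycle, by joining the two alkene carbons that hang from C1 and C4, and the oxirane made nine steps earlier holds these carbons cis on C5–C6, so that a cis-fused six-membered ring is the only closure open to them. No stereocentre is formed or touched, and both C4 epimers can cyclise. The selectivity needed is chemoselectivity against the C8=C9 and C10=C11 alkenes of the dienyl chain: both partners of the wanted closure are monosubstituted, whereas C8=C9 is trisubstituted, is flanked by the silyloxy-bearing C7 and the quaternary C5, and could enter a five-membered closure only through a disubstituted ruthenium carbene. High dilution should suppress cross-metathesis at C10=C11.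

Step 13
Reactants: 20 (1S,5RS,6S)-6-[(1S,2E,4E)-6-{[tert-butyl(diphenyl)silyl]oxy}-3-methyl-1-[(triethylsilyl)oxy]hexa-2,4-dien-1-yl]-5-hydroxy-7-oxabicyclo[4.1.0]hept-3-en-2-one
Product: 21 (1S,5RS,6R)-5-[(tert-butyldimethylsilyl)oxy]-6-[(1S,2E,4E)-6-{[tert-butyl(diphenyl)silyl]oxy}-3-methyl-1-[(triethylsilyl)oxy]hexa-2,4-dien-1-yl]-7-oxabicyclo[4.1.0]hept-3-en-2-one
Conditions: t-BuMe2SiOTf, 2,6-lutidine, CH2Cl2, −78 °C
Reagents that add atoms: tert-butyldimethylsilyl trifluoromethanesulfonate, CC(C)(C)[Si](C)(C)OS(=O)(=O)C(F)(F)F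
Why: Silylation of the hindered secondary alcohol with the silyl triflate under conditions that enone and oxirane tolerate; it keeps C4 at the alcohol level so that C1 is the only ketone.

Step 14
Reactants: 21 (1S,5RS,6R)-5-[(tert-butyldimethylsilyl)oxy]-6-[(1S,2E,4E)-6-{[tert-butyl(diphenyl)silyl]oxy}-3-methyl-1-[(triethylsilyl)oxy]hexa-2,4-dien-1-yl]-7-oxabicyclo[4.1.0]hept-3-en-2-one
Product: 22 (1S,5RS,6S)-5-[(tert-butyldimethylsilyl)oxy]-6-[(1S,2E,4E)-6-{[tert-butyl(diphenyl)silyl]oxy}-3-methyl-1-[(triethylsilyl)oxy]hexa-2,4-dien-1-yl]-3-(hydroxymethyl)-7-oxabicyclo[4.1.0]hept-3-en-2-one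
Conditions: aq. CH2O (37 %), DMAP (0.5 equiv), THF/H2O, rt
Reagents that add atoms: formaldehyde, C=O
Why: Morita–Baylis–Hillman hydroxymethylation, in which DMAP adds to C3, the enolate of the C1 ketone attacks formaldehyde at C2 and DMAP is expelled; the regiochemistry is unambiguous because C4 is still a silyl ether, and the oxirane lies on the far side of the ketone.

Step 15
Reactants: 22 (1S,5RS,6S)-5-[(tert-butyldimethylsilyl)oxy]-6-[(1S,2E,4E)-6-{[tert-butyl(diphenyl)silyl]oxy}-3-methyl-1-[(triethylsilyl)oxy]hexa-2,4-dien-1-yl]-3-(hydroxymethyl)-7-oxabicyclo[4.1.0]hept-3-en-2-one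
Product: 23 (1S,5RS,6R)-5-[(tert-butyldimethylsilyl)oxy]-6-[(1S,2E,4E)-6-{[tert-butyl(diphenyl)silyl]oxy}-1-hydroxy-3-methylhexa-2,4-dien-1-yl]-3-(hydroxymethyl)-7-oxabicyclo[4.1.0]hept-3-en-2-one
Conditions: HF·pyridine, pyridine, THF, 0 °C
Reagents that add atoms: none
Why: Selective desilylation: buffered HF·pyridine should cleave the triethylsilyl ether much faster than the hindered secondary tert-butyldimethylsilyl and the tert-butyldiphenylsilyl ethers, without the protic acid that could ionise the dienylic C7 position.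

Step 16
Reactants: 23 (1S,5RS,6R)-5-[(tert-butyldimethylsilyl)oxy]-6-[(1S,2E,4E)-6-{[tert-butyl(diphenyl)silyl]oxy}-1-hydroxy-3-methylhexa-2,4-dien-1-yl]-3-(hydroxymethyl)-7-oxabicyclo[4.1.0]hept-3-en-2-one
Product: 24 [(1S,5RS,6R)-6-[(1S,2E,4E)-1-acetoxy-6-{[tert-butyl(diphenyl)silyl]oxy}-3-methylhexa-2,4-dien-1-yl]-5-[(tert-butyldimethylsilyl)oxy]-2-oxo-7-oxabicyclo[4.1.0]hept-3-en-3-yl]methyl acetate
Conditions: Ac2O, Et3N, DMAP (cat.), CH2Cl2, 0 °C
Reagents that add atoms: acetic anhydride, CC(=O)OC(C)=O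
Why: DMAP-catalysed acylation should esterify the primary allylic and the hindered secondary hydroxyl in one operation.

Step 17
Reactants: 24 [(1S,5RS,6R)-6-[(1S,2E,4E)-1-acetoxy-6-{[tert-butyl(diphenyl)silyl]oxy}-3-methylhexa-2,4-dien-1-yl]-5-[(tert-butyldimethylsilyl)oxy]-2-oxo-7-oxabicyclo[4.1.0]hept-3-en-3-yl]methyl acetate
Product: 25 [(1S,5RS,6R)-6-[(1S,2E,4E)-1-acetoxy-6-hydroxy-3-methylhexa-2,4-dien-1-yl]-5-hydroxy-2-oxo-7-oxabicyclo[4.1.0]hept-3-en-3-yl]methyl acetate
Conditions: HF·pyridine (excess), THF, 0 °C → rt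
Reagents that add atoms: none
Why: Fluoride-mediated global desilylation under weakly acidic, non-basic conditions, which should spare both acetates (no acyl migration), the oxirane and the enone.

Step 18
Reactants: 25 [(1S,5RS,6R)-6-[(1S,2E,4E)-1-acetoxy-6-hydroxy-3-methylhexa-2,4-dien-1-yl]-5-hydroxy-2-oxo-7-oxabicyclo[4.1.0]hept-3-en-3-yl]methyl acetate
Product: 26 [(1R,6S)-1-[(1S,2E,4E)-1-acetoxy-3-methyl-6-oxohexa-2,4-dien-1-yl]-2,5-dioxo-7-oxabicyclo[4.1.0]hept-3-en-4-yl]methyl acetate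
Conditions: Dess–Martin periodinane (3 equiv), NaHCO3, CH2Cl2, 0 °C → rt
Reagents that add atoms: none
Why: Dess–Martin oxidation of the two remaining allylic alcohols: the ring carbinol gives the ene-dione and thereby erases the temporary C4 stereocentre, and the primary alcohol gives the dienal, while the buffered neutral medium leaves the oxirane, the C7 acetate and the alkene geometry untouched.

**Compound list**

1 | 2,2-dimethyl-1,3-dioxan-5-one | CC1(C)OCC(=O)CO1 | starting material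
2 | ethyl 2-(triphenyl-λ5-phosphanylidene)acetate | CCOC(=O)C=P(c1ccccc1)(c1ccccc1)c1ccccc1 | starting material
3 | ethyl 2-(2,2-dimethyl-1,3-dioxan-5-ylidene)acetate | CCOC(=O)C=C1COC(C)(C)OC1 | intermediate
4 | 2-(2,2-dimethyl-1,3-dioxan-5-ylidene)ethan-1-ol | OCC=C1COC(C)(C)OC1 | intermediate
5 | [(2R)-6,6-dimethyl-1,5,7-trioxaspiro[2.5]octan-2-yl]methanol | OC[C@H]1OC12COC(C)(C)OC2 | intermediate
6 | (2S)-6,6-dimethyl-1,5,7-trioxaspiro[2.5]octane-2-carboxylic acid | OC(=O)[C@H]1OC12COC(C)(C)OC2 | intermediate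
7 | (1S,5S)-5-(hydroxymethyl)-3,6-dioxabicyclo[3.1.0]hexan-2-one | O=C1OC[C@]2(CO)O[C@@H]21 | intermediate
8 | (1S,5S)-4-oxo-3,6-dioxabicyclo[3.1.0]hexane-1-carbaldehyde | O=C1OC[C@]2(C=O)O[C@@H]21 | intermediate
9 | (2E)-pent-2-en-4-yn-1-ol | OC/C=C/C#C | starting material
10 | tert-butyl[(2E)-pent-2-en-4-yn-1-yloxy]diphenylsilane | C#C/C=C/CO[Si](c1ccccc1)(c1ccccc1)C(C)(C)C | intermediate
11 | [(1E,3E)-5-{[tert-butyl(diphenyl)silyl]oxy}-2-methylpenta-1,3-dien-1-yl]dimethylalumane | C[Al](C)/C=C(C)/C=C/CO[Si](c1ccccc1)(c1ccccc1)C(C)(C)C | intermediate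
12 | tert-butyl{[(2E,4E)-5-iodo-4-methylpenta-2,4-dien-1-yl]oxy}diphenylsilane | I/C=C(C)/C=C/CO[Si](c1ccccc1)(c1ccccc1)C(C)(C)C | intermediate
13 | [(1E,3E)-5-{[tert-butyl(diphenyl)silyl]oxy}-2-methylpenta-1,3-dien-1-yl]lithium | [Li]/C=C(C)/C=C/CO[Si](c1ccccc1)(c1ccccc1)C(C)(C)C | intermediate
14 | bromo[(1E,3E)-5-{[tert-butyl(diphenyl)silyl]oxy}-2-methylpenta-1,3-dien-1-yl]magnesium | Br[Mg]/C=C(C)/C=C/CO[Si](c1ccccc1)(c1ccccc1)C(C)(C)C | intermediate
15 | (1S,5R)-5-[(1S,2E,4E)-6-{[tert-butyl(diphenyl)silyl]oxy}-1-hydroxy-3-methylhexa-2,4-dien-1-yl]-3,6-dioxabicyclo[3.1.0]hexan-2-one (formed as its bromomagnesium alkoxide) | O=C1OC[C@]2([C@H](/C=C(C)/C=C/CO[Si](c3ccccc3)(c3ccccc3)C(C)(C)C)O)O[C@@H]21 | intermediate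
16 | (1S,5S)-5-[(1S,2E,4E)-6-{[tert-butyl(diphenyl)silyl]oxy}-3-methyl-1-[(triethylsilyl)oxy]hexa-2,4-dien-1-yl]-3,6-dioxabicyclo[3.1.0]hexan-2-one | O=C1OC[C@]2([C@H](/C=C(C)/C=C/CO[Si](c3ccccc3)(c3ccccc3)C(C)(C)C)O[Si](CC)(CC)CC)O[C@@H]21 | intermediate
17 | (2S,3S)-3-[(1S,2E,4E)-6-{[tert-butyl(diphenyl)silyl]oxy}-3-methyl-1-[(triethylsilyl)oxy]hexa-2,4-dien-1-yl]-3-(hydroxymethyl)-N-methoxy-N-methyloxirane-2-carboxamide | OC[C@]1([C@H](/C=C(C)/C=C/CO[Si](c2ccccc2)(c2ccccc2)C(C)(C)C)O[Si](CC)(CC)CC)O[C@@H]1C(=O)N(C)OC | intermediate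
18 | (2S,3S)-3-[(1S,2E,4E)-6-{[tert-butyl(diphenyl)silyl]oxy}-3-methyl-1-[(triethylsilyl)oxy]hexa-2,4-dien-1-yl]-3-formyl-N-methoxy-N-methyloxirane-2-carboxamide | O=C[C@]1([C@H](/C=C(C)/C=C/CO[Si](c2ccccc2)(c2ccccc2)C(C)(C)C)O[Si](CC)(CC)CC)O[C@@H]1C(=O)N(C)OC | intermediate
19 | 1-[(2S,3S)-3-[(1S,2E,4E)-6-{[tert-butyl(diphenyl)silyl]oxy}-3-methyl-1-[(triethylsilyl)oxy]hexa-2,4-dien-1-yl]-3-[(1RS)-1-hydroxyprop-2-en-1-yl]oxiran-2-yl]prop-2-en-1-one | C=CC(O)[C@]1([C@H](/C=C(C)/C=C/CO[Si](c2ccccc2)(c2ccccc2)C(C)(C)C)O[Si](CC)(CC)CC)O[C@@H]1C(=O)C=C | intermediate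
20 | (1S,5RS,6S)-6-[(1S,2E,4E)-6-{[tert-butyl(diphenyl)silyl]oxy}-3-methyl-1-[(triethylsilyl)oxy]hexa-2,4-dien-1-yl]-5-hydroxy-7-oxabicyclo[4.1.0]hept-3-en-2-one | C1=CC(O)[C@]2([C@H](/C=C(C)/C=C/CO[Si](c3ccccc3)(c3ccccc3)C(C)(C)C)O[Si](CC)(CC)CC)O[C@@H]2C1=O | intermediate
21 | (1S,5RS,6R)-5-[(tert-butyldimethylsilyl)oxy]-6-[(1S,2E,4E)-6-{[tert-butyl(diphenyl)silyl]oxy}-3-methyl-1-[(triethylsilyl)oxy]hexa-2,4-dien-1-yl]-7-oxabicyclo[4.1.0]hept-3-en-2-one | C1=CC(O[Si](C)(C)C(C)(C)C)[C@]2([C@H](/C=C(C)/C=C/CO[Si](c3ccccc3)(c3ccccc3)C(C)(C)C)O[Si](CC)(CC)CC)O[C@@H]2C1=O | intermediate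
22 | (1S,5RS,6S)-5-[(tert-butyldimethylsilyl)oxy]-6-[(1S,2E,4E)-6-{[tert-butyl(diphenyl)silyl]oxy}-3-methyl-1-[(triethylsilyl)oxy]hexa-2,4-dien-1-yl]-3-(hydroxymethyl)-7-oxabicyclo[4.1.0]hept-3-en-2-one | OCC1=CC(O[Si](C)(C)C(C)(C)C)[C@]2([C@H](/C=C(C)/C=C/CO[Si](c3ccccc3)(c3ccccc3)C(C)(C)C)O[Si](CC)(CC)CC)O[C@@H]2C1=O | intermediate
23 | (1S,5RS,6R)-5-[(tert-butyldimethylsilyl)oxy]-6-[(1S,2E,4E)-6-{[tert-butyl(diphenyl)silyl]oxy}-1-hydroxy-3-methylhexa-2,4-dien-1-yl]-3-(hydroxymethyl)-7-oxabicyclo[4.1.0]hept-3-en-2-one | OCC1=CC(O[Si](C)(C)C(C)(C)C)[C@]2([C@H](/C=C(C)/C=C/CO[Si](c3ccccc3)(c3ccccc3)C(C)(C)C)O)O[C@@H]2C1=O | intermediate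
24 | [(1S,5RS,6R)-6-[(1S,2E,4E)-1-acetoxy-6-{[tert-butyl(diphenyl)silyl]oxy}-3-methylhexa-2,4-dien-1-yl]-5-[(tert-butyldimethylsilyl)oxy]-2-oxo-7-oxabicyclo[4.1.0]hept-3-en-3-yl]methyl acetate | CC(=O)OCC1=CC(O[Si](C)(C)C(C)(C)C)[C@]2([C@H](/C=C(C)/C=C/CO[Si](c3ccccc3)(c3ccccc3)C(C)(C)C)OC(C)=O)O[C@@H]2C1=O | intermediate
25 | [(1S,5RS,6R)-6-[(1S,2E,4E)-1-acetoxy-6-hydroxy-3-methylhexa-2,4-dien-1-yl]-5-hydroxy-2-oxo-7-oxabicyclo[4.1.0]hept-3-en-3-yl]methyl acetate | CC(=O)OCC1=CC(O)[C@]2([C@H](/C=C(C)/C=C/CO)OC(C)=O)O[C@@H]2C1=O | intermediate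
26 | [(1R,6S)-1-[(1S,2E,4E)-1-acetoxy-3-methyl-6-oxohexa-2,4-dien-1-yl]-2,5-dioxo-7-oxabicyclo[4.1.0]hept-3-en-4-yl]methyl acetate | CC(=O)OCC1=CC(=O)[C@]2([C@H](/C=C(C)/C=C/C=O)OC(C)=O)O[C@@H]2C1=O | target

Total: 18 steps. Longest linear sequence: 16 steps (1–5 and 8–18); the side-chain branch (steps 6 and 7) joins in step 8.

Steps most likely to fail:

Step 8. What may go wrong: loss of facial control, because if magnesium does not hold the formyl and oxirane oxygens together, attack through an open, dipole-controlled conformer would give the C7 epimer. Fallback (reagent control in place of substrate control): setting out from 8 and 12, a Nozaki–Hiyama–Kishi coupling (CrCl2, catalytic NiCl2, a chiral oxazoline sulfonamide ligand, Et3N, THF, rt), in which the ligand on chromium and not the oxirane would choose the aldehyde face, should give carbinol 15 as an isolated compound. Silylation (Et3SiOTf, 2,6-lutidine) would bring it back to the route at 16. No new compound would arise (F0).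

Step 12. What may go wrong: diversion of the ruthenium carbene onto the dienyl chain (five-membered closure at C8=C9, cross-metathesis at C10=C11) or isomerisation of the allylic alcohol by ruthenium hydrides. Fallback (anionic closure with a cis-vinylene linchpin in place of metathesis): setting out from 18, (Z)-2-(tributylstannyl)ethenyllithium, made from (Z)-1,2-bis(tributylstannyl)ethene and MeLi in THF at −78 °C, would add to the aldehyde to give the (Z)-3-(tributylstannyl)allylic alcohol F1. Iododestannylation (I2, CH2Cl2, 0 °C) would give the (Z)-3-iodoallylic alcohol F2. With t-BuLi (3 equiv, THF, −100 °C) iodine–lithium exchange should outrun attack on the amide, and the alkenyllithium would acylate itself on the N-methoxy-N-methylamide (Parham-type cyclisation), which comes back to the route at 20.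

Step 14. What may go wrong: no turnover, because amine addition at the hindered C3 stays reversible without capture of formaldehyde, or the epoxy enone degrades under the basic aqueous conditions. Fallback (cross-coupling in place of organocatalysis): setting out from 21, α-iodination (I2, pyridine, CH2Cl2, rt) would give the 3-iodo enone F3, and Stille coupling with (tributylstannyl)methanol (Pd(PPh3)4, dioxane, 80 °C) would come back to the route at 22.

Further compounds
F0 | step 8 | none | none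
F1 | step 12 | (2S,3S)-3-[(1S,2E,4E)-6-{[tert-butyl(diphenyl)silyl]oxy}-3-methyl-1-[(triethylsilyl)oxy]hexa-2,4-dien-1-yl]-3-[(1RS,2Z)-1-hydroxy-3-(tributylstannyl)prop-2-en-1-yl]-N-methoxy-N-methyloxirane-2-carboxamide | CCCC[Sn](CCCC)(CCCC)/C=C\C(O)[C@]1([C@H](/C=C(C)/C=C/CO[Si](c2ccccc2)(c2ccccc2)C(C)(C)C)O[Si](CC)(CC)CC)O[C@@H]1C(=O)N(C)OC
F2 | step 12 | (2S,3S)-3-[(1S,2E,4E)-6-{[tert-butyl(diphenyl)silyl]oxy}-3-methyl-1-[(triethylsilyl)oxy]hexa-2,4-dien-1-yl]-3-[(1RS,2Z)-1-hydroxy-3-iodoprop-2-en-1-yl]-N-methoxy-N-methyloxirane-2-carboxamide | I/C=C\C(O)[C@]1([C@H](/C=C(C)/C=C/CO[Si](c2ccccc2)(c2ccccc2)C(C)(C)C)O[Si](CC)(CC)CC)O[C@@H]1C(=O)N(C)OC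
F3 | step 14 | (1S,5RS,6S)-5-[(tert-butyldimethylsilyl)oxy]-6-[(1S,2E,4E)-6-{[tert-butyl(diphenyl)silyl]oxy}-3-methyl-1-[(triethylsilyl)oxy]hexa-2,4-dien-1-yl]-3-iodo-7-oxabicyclo[4.1.0]hept-3-en-2-one | IC1=CC(O[Si](C)(C)C(C)(C)C)[C@]2([C@H](/C=C(C)/C=C/CO[Si](c3ccccc3)(c3ccccc3)C(C)(C)C)O[Si](CC)(CC)CC)O[C@@H]2C1=O
A1 | direct plan | tert-butyl{[(3S,4E,6E)-8,8-dimethoxy-5-methylocta-4,6-dien-1-yn-3-yl]oxy}dimethylsilane | C#C[C@H](/C=C(C)/C=C/C(OC)OC)O[Si](C)(C)C(C)(C)C
A2 | direct plan | 2-[(1S,2E,4E)-1-(tert-butyldimethylsilyloxy)-6,6-dimethoxy-3-methylhexa-2,4-dien-1-yl]-5-[(tert-butyldimethylsilyloxy)methyl]-4-methoxyphenol | COc1cc([C@H](/C=C(C)/C=C/C(OC)OC)O[Si](C)(C)C(C)(C)C)c(O)cc1CO[Si](C)(C)C(C)(C)C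
A3 | direct plan | 2-[(1S,2E,4E)-1-hydroxy-6,6-dimethoxy-3-methylhexa-2,4-dien-1-yl]-5-(hydroxymethyl)-4,4-dimethoxycyclohexa-2,5-dien-1-one | O=C1C=C(CO)C(OC)(OC)C=C1[C@H](/C=C(C)/C=C/C(OC)OC)O
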